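**Plan**
- Target 1 is an achiral biflavone ether: an acacetin-type unit (5,7-dihydroxy-4'-methoxyflavone) whose C8 oxygen is also O4' of an apigenin-type unit.
- Cuts: O1–C2 and C2–C3 of both pyranone rings, C4–C4a of the acacetin-type unit (C-acetyl), and, centrally, the C4'–C3' and C5'–C6' bonds of ring B of the apigenin-type unit.
- Enabling feature: the ether oxygen sits on C8 between the oxygenated C7 and C8a, where aryl C–O coupling is crowded. Ring B on its other side is a bare 1,4-phenylene (O on C4', carbon on C1', four CH), which a 5-carboxylated 2-pyrone (four ring carbons plus the future C2) and a two-carbon alkyne already bound to that oxygen can assemble.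
- Forward order: phenol → aryl ethynyl ether → ring B by pyrone Diels–Alder/CO2 loss → C-acetylation → pyranone ring of the acacetin-type unit (chalcone, I2/DMSO) → pyranone ring of the apigenin-type unit (Baker–Venkataraman on the ring-B carboxyl) → global deprotection.
- Stereochemistry: 1 has no stereocentre. The E-dichlorovinyl ether, the E-chalcone, a racemic flavanone and a racemic bridged adduct are transient.

Key step: step 5

Assumption: aldehyde 2 is taken as a purchasable building block, and a 2,6-disubstituted terminal aryl ethynyl ether is taken to survive brief handling in cold solution.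

**Step 1**
Reactants: 2 2,6-dihydroxy-4-methoxybenzaldehyde
Product: 3 2,6-bis(benzyloxy)-4-methoxybenzaldehyde
Conditions: BnBr (2.3 equiv), K2CO3, DMF, 60 °C
Reagents that add atoms: benzyl bromide, BrCc1ccccc1
Why: Williamson ether synthesis, in which both chelated phenols are alkylated under carbonate in warm DMF, as is routine for 2,6-dihydroxybenzaldehydes.

**Step 2**
Reactants: 3 2,6-bis(benzyloxy)-4-methoxybenzaldehyde
Product: 5 2,6-bis(benzyloxy)-4-methoxyphenol, via aryl formate 4 (not isolated)
Conditions: mCPBA, CH2Cl2, 0 °C → rt; then K2CO3 (cat.), MeOH, rt, under N2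
Reagents that add atoms: mCPBA (3-chloroperoxybenzoic acid), OOC(=O)c1cccc(Cl)c1
Why: Dakin-type Baeyer–Villiger oxidation, in which the electron-rich trialkoxyaryl group migrates to oxygen in preference to hydrogen to give formate 4, and mild methanolysis then frees the phenol only after the oxidant is gone.

**Step 3**
Reactants: 5 2,6-bis(benzyloxy)-4-methoxyphenol; 6 trichloroethylene
Product: 7 1,3-bis(benzyloxy)-2-{[(E)-1,2-dichloroethenyl]oxy}-5-methoxybenzene
Conditions: K2CO3, DMF, 70 °C
Reagents that add atoms: none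
Why: Vinylic substitution by elimination–addition: carbonate dehydrochlorinates 6 to dichloroacetylene in the flask and the phenoxide adds to it in anti fashion to give the E-dichlorovinyl ether; the rod-shaped sp electrophile is indifferent to the two flanking benzyloxy groups.

**Step 4**
Reactants: 7 1,3-bis(benzyloxy)-2-{[(E)-1,2-dichloroethenyl]oxy}-5-methoxybenzene
Product: 10 1,3-bis(benzyloxy)-2-(ethynyloxy)-5-methoxybenzene, via chloroethynyl ether 8 (not isolated), via lithium acetylide 9 (not isolated)
Conditions: n-BuLi (2.2 equiv), THF, −78 → −40 °C; then H2O, −78 °C; cold work-up, used at once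
Reagents that add atoms: none
Why: Dehydrochlorination followed by lithium–chlorine exchange, the standard conversion of 1,2-dichlorovinyl ethers into ynol ethers: the first equivalent of n-BuLi eliminates HCl to chloroalkyne 8, the second gives acetylide 9, and water protonates it; at −78 °C ring lithiation and benzylic deprotonation should not compete.

**Step 5**
Reactants: 10 1,3-bis(benzyloxy)-2-(ethynyloxy)-5-methoxybenzene; 11 methyl coumalate (methyl 2-oxo-2H-pyran-5-carboxylate)
Product: 13 methyl 4-[2,6-bis(benzyloxy)-4-methoxyphenoxy]benzoate, via bridged lactone 12 (not isolated)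
Conditions: 11 (2 equiv), PhMe, 110 °C, sealed tube
Reagents that add atoms: none
Why: Proposed new method: the electron-rich ynol ether (largest HOMO coefficient on its terminal CH carbon) should add across C3/C6 of the electron-poor pyrone in an inverse-electron-demand [4+2] cycloaddition, terminal carbon to C6 (activated by both the lactone carbonyl and the C5 ester) and oxygen-bearing carbon to C3, giving bridged lactone 12, which at 110 °C loses CO2 by retro-[4+2] and delivers the benzoate already aromatic, with no oxidant. The closest known reaction type is the thermal Diels–Alder/decarboxylation of methyl coumalate with terminal alkynes, enol ethers and ketene acetals to para-substituted benzoates; an aryl alkynyl ether is polarised in the same sense as those donors and, having no β-hydrogen on its O-substituent, cannot fragment to a ketene on heating. The new benzene ring (ring B of the apigenin-type unit) is closed by intermolecular (4+2) annulation, which forms both new C–C bonds (C4'–C3' and C5'–C6') in one operation, followed by extrusion of the lactone bridge; no chain cyclisation is involved. No stereocentre is created in 13, since the two bridgehead centres of racemic 12 become sp2 on loss of CO2. The selectivity needed is para rather than meta placement of the ester relative to the aryloxy group, and the matched polarisation secures it (positive charge builds on the oxygen-bearing alkyne carbon while the nucleophilic terminus engages C6); excess 11 in acid-free toluene is meant to let cycloaddition outrun hydration or oligomerisation of 10.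

**Step 6**
Reactants: 13 methyl 4-[2,6-bis(benzyloxy)-4-methoxyphenoxy]benzoate
Product: 14 methyl 4-(2,6-dihydroxy-4-methoxyphenoxy)benzoate
Conditions: H2 (1 atm), 10% Pd/C, EtOAc/MeOH, rt
Reagents that add atoms: none
Why: Catalytic hydrogenolysis of benzyl aryl ethers, which leaves the diaryl ether and the methyl ester untouched and gives a symmetric resorcinol.

**Step 7**
Reactants: 14 methyl 4-(2,6-dihydroxy-4-methoxyphenoxy)benzoate
Product: 15 methyl 4-(3-acetyl-2,6-dihydroxy-4-methoxyphenoxy)benzoate
Conditions: AcOH, BF3·OEt2, 80 °C; then aq. NaOAc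
Reagents that add atoms: acetic acid, CC(=O)O
Why: Friedel–Crafts (Nencki-type) C-acylation: the two free positions of the resorcinol ring are equivalent and phloroglucinol-like in activation (ortho to OH, para to OH, ortho to OMe) while the benzoate ring is deactivated, so a single mono-ketone is expected, held as its boron chelate against a second acylation.

**Step 8**
Reactants: 15 methyl 4-(3-acetyl-2,6-dihydroxy-4-methoxyphenoxy)benzoate
Product: 16 methyl 4-[3-acetyl-6-(benzyloxy)-2-hydroxy-4-methoxyphenoxy]benzoate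
Conditions: BnBr (1.05 equiv), K2CO3, acetone, 50 °C
Reagents that add atoms: benzyl bromide, BrCc1ccccc1
Why: Regioselective Williamson etherification: the hydroxyl para to the acetyl group is unchelated and more acidic, whereas the ortho hydroxyl is hydrogen-bonded to the ketone, the usual selectivity of 2,4-dihydroxyacetophenones; the mild base keeps an O-to-O Smiles shift of the benzoate ring out of reach.

**Step 9**
Reactants: 16 methyl 4-[3-acetyl-6-(benzyloxy)-2-hydroxy-4-methoxyphenoxy]benzoate; 17 4-methoxybenzaldehyde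
Product: 18 4-{6-(benzyloxy)-2-hydroxy-4-methoxy-3-[(2E)-3-(4-methoxyphenyl)prop-2-enoyl]phenoxy}benzoic acid
Conditions: 17 (1.5 equiv), KOH (50% aq.), EtOH, rt; then 1 M HCl
Reagents that add atoms: potassium hydroxide (oxygen of the new carboxyl OH), [K+].[OH-]
Why: Claisen–Schmidt condensation with concurrent saponification: the ketone enolate condenses with the non-enolisable aldehyde and dehydrates to the E-enone, while the same aqueous base hydrolyses the methyl ester, which is needed as the free acid in step 12.

**Step 10**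
Reactants: 18 4-{6-(benzyloxy)-2-hydroxy-4-methoxy-3-[(2E)-3-(4-methoxyphenyl)prop-2-enoyl]phenoxy}benzoic acid
Product: 20 4-{[7-(benzyloxy)-5-methoxy-2-(4-methoxyphenyl)-4-oxo-4H-chromen-8-yl]oxy}benzoic acid, via flavanone 19 (not isolated)
Conditions: I2 (10 mol%), DMSO, 130 °C
Reagents that add atoms: none
Why: Iodine/DMSO oxidative cyclisation of a 2'-hydroxychalcone: 6-endo oxa-Michael closure gives flavanone 19, which iodine dehydrogenates while DMSO re-oxidises the HI formed; only one phenol is free, so the aryloxy group can end up only on C8.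

**Step 11**
Reactants: 21 2',4',6'-trihydroxyacetophenone
Product: 22 1-[2,4-bis(benzyloxy)-6-hydroxyphenyl]ethan-1-one
Conditions: BnBr (2.1 equiv), K2CO3, DMF, rt
Reagents that add atoms: benzyl bromide, BrCc1ccccc1
Why: Williamson etherification of phloroacetophenone, which should stop at the bis-ether because the last hydroxyl is chelated to the ketone.

**Step 12**
Reactants: 20 4-{[7-(benzyloxy)-5-methoxy-2-(4-methoxyphenyl)-4-oxo-4H-chromen-8-yl]oxy}benzoic acid; 22 1-[2,4-bis(benzyloxy)-6-hydroxyphenyl]ethan-1-one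
Product: 23 2-acetyl-3,5-bis(benzyloxy)phenyl 4-{[7-(benzyloxy)-5-methoxy-2-(4-methoxyphenyl)-4-oxo-4H-chromen-8-yl]oxy}benzoate
Conditions: EDC·HCl, 4-(dimethylamino)pyridine (cat.), CH2Cl2/DMF, rt
Reagents that add atoms: none
Why: Steglich esterification (carbodiimide activation with pyridine-type acyl transfer), routinely used to O-acylate chelated 2-hydroxyacetophenones ahead of a Baker–Venkataraman rearrangement.

**Step 13**
Reactants: 23 2-acetyl-3,5-bis(benzyloxy)phenyl 4-{[7-(benzyloxy)-5-methoxy-2-(4-methoxyphenyl)-4-oxo-4H-chromen-8-yl]oxy}benzoate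
Product: 25 5,7-bis(benzyloxy)-2-(4-{[7-(benzyloxy)-5-methoxy-2-(4-methoxyphenyl)-4-oxo-4H-chromen-8-yl]oxy}phenyl)-4H-chromen-4-one, via diketone 24 (not isolated)
Conditions: KOt-Bu (2.5 equiv), THF, 0 °C → rt; AcOH quench; then p-toluenesulfonic acid monohydrate (cat.), PhMe, 90 °C
Reagents that add atoms: none
Why: Baker–Venkataraman rearrangement followed by acid cyclodehydration: the ketone enolate attacks the neighbouring aryl ester in an intramolecular Claisen condensation to give 1,3-diketone 24, whose phenol then closes onto the enolised ketone with loss of water; the existing flavone has no site that tert-butoxide should engage at 0 °C.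

**Step 14**
Reactants: 25 5,7-bis(benzyloxy)-2-(4-{[7-(benzyloxy)-5-methoxy-2-(4-methoxyphenyl)-4-oxo-4H-chromen-8-yl]oxy}phenyl)-4H-chromen-4-one
Product: 1 5,7-dihydroxy-2-(4-{[5,7-dihydroxy-2-(4-methoxyphenyl)-4-oxo-4H-chromen-8-yl]oxy}phenyl)-4H-chromen-4-one
Conditions: BCl3 (1 M in CH2Cl2, 10 equiv), C6HMe5, CH2Cl2, −78 °C → rt; then MeOH/H2O
Reagents that add atoms: none
Why: Lewis-acid ether cleavage: BCl3 with pentamethylbenzene as benzyl-cation trap removes the three benzyl ethers in the cold, and on warming the boron chelate between the C4 carbonyl and the peri C5 methoxy group delivers chloride to that methyl only, so the non-chelating 4'-methoxy group should be kept.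

**Compound list**
1 | 5,7-dihydroxy-2-(4-{[5,7-dihydroxy-2-(4-methoxyphenyl)-4-oxo-4H-chromen-8-yl]oxy}phenyl)-4H-chromen-4-one | COc1ccc(-c2cc(=O)c3c(O)cc(O)c(Oc4ccc(-c5cc(=O)c6c(O)cc(O)cc6o5)cc4)c3o2)cc1 | target
2 | 2,6-dihydroxy-4-methoxybenzaldehyde | COc1cc(O)c(C=O)c(O)c1 | starting material
3 | 2,6-bis(benzyloxy)-4-methoxybenzaldehyde | COc1cc(OCc2ccccc2)c(C=O)c(OCc2ccccc2)c1 | intermediate
4 | 2,6-bis(benzyloxy)-4-methoxyphenyl formate (not isolated) | COc1cc(OCc2ccccc2)c(OC=O)c(OCc2ccccc2)c1 | intermediate
5 | 2,6-bis(benzyloxy)-4-methoxyphenol | COc1cc(OCc2ccccc2)c(O)c(OCc2ccccc2)c1 | intermediate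
6 | trichloroethylene | ClC=C(Cl)Cl | starting material
7 | 1,3-bis(benzyloxy)-2-{[(E)-1,2-dichloroethenyl]oxy}-5-methoxybenzene | COc1cc(OCc2ccccc2)c(O/C(Cl)=C\Cl)c(OCc2ccccc2)c1 | intermediate
8 | 1,3-bis(benzyloxy)-2-[(chloroethynyl)oxy]-5-methoxybenzene (not isolated) | COc1cc(OCc2ccccc2)c(OC#CCl)c(OCc2ccccc2)c1 | intermediate
9 | {[2,6-bis(benzyloxy)-4-methoxyphenoxy]ethynyl}lithium (not isolated) | COc1cc(OCc2ccccc2)c(OC#C[Li])c(OCc2ccccc2)c1 | intermediate
10 | 1,3-bis(benzyloxy)-2-(ethynyloxy)-5-methoxybenzene | COc1cc(OCc2ccccc2)c(OC#C)c(OCc2ccccc2)c1 | intermediate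
11 | methyl coumalate (methyl 2-oxo-2H-pyran-5-carboxylate) | COC(=O)c1ccc(=O)oc1 | starting material
12 | methyl 5-[2,6-bis(benzyloxy)-4-methoxyphenoxy]-3-oxo-2-oxabicyclo[2.2.2]octa-5,7-diene-7-carboxylate (racemic, not isolated) | COC(=O)C1=CC2C(=O)OC1C=C2Oc1c(OCc2ccccc2)cc(OC)cc1OCc1ccccc1 | intermediate
13 | methyl 4-[2,6-bis(benzyloxy)-4-methoxyphenoxy]benzoate | COC(=O)c1ccc(Oc2c(OCc3ccccc3)cc(OC)cc2OCc2ccccc2)cc1 | intermediate
14 | methyl 4-(2,6-dihydroxy-4-methoxyphenoxy)benzoate | COC(=O)c1ccc(Oc2c(O)cc(OC)cc2O)cc1 | intermediate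
15 | methyl 4-(3-acetyl-2,6-dihydroxy-4-methoxyphenoxy)benzoate | COC(=O)c1ccc(Oc2c(O)cc(OC)c(C(C)=O)c2O)cc1 | intermediate
16 | methyl 4-[3-acetyl-6-(benzyloxy)-2-hydroxy-4-methoxyphenoxy]benzoate | COC(=O)c1ccc(Oc2c(OCc3ccccc3)cc(OC)c(C(C)=O)c2O)cc1 | intermediate
17 | 4-methoxybenzaldehyde | COc1ccc(C=O)cc1 | starting material
18 | 4-{6-(benzyloxy)-2-hydroxy-4-methoxy-3-[(2E)-3-(4-methoxyphenyl)prop-2-enoyl]phenoxy}benzoic acid | COc1ccc(/C=C/C(=O)c2c(OC)cc(OCc3ccccc3)c(Oc3ccc(C(=O)O)cc3)c2O)cc1 | intermediate
19 | 4-{[7-(benzyloxy)-5-methoxy-2-(4-methoxyphenyl)-4-oxo-3,4-dihydro-2H-chromen-8-yl]oxy}benzoic acid (racemic flavanone, not isolated) | COc1ccc(C2CC(=O)c3c(OC)cc(OCc4ccccc4)c(Oc4ccc(C(=O)O)cc4)c3O2)cc1 | intermediate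
20 | 4-{[7-(benzyloxy)-5-methoxy-2-(4-methoxyphenyl)-4-oxo-4H-chromen-8-yl]oxy}benzoic acid | COc1ccc(-c2cc(=O)c3c(OC)cc(OCc4ccccc4)c(Oc4ccc(C(=O)O)cc4)c3o2)cc1 | intermediate
21 | 2',4',6'-trihydroxyacetophenone | CC(=O)c1c(O)cc(O)cc1O | starting material
22 | 1-[2,4-bis(benzyloxy)-6-hydroxyphenyl]ethan-1-one | CC(=O)c1c(O)cc(OCc2ccccc2)cc1OCc1ccccc1 | intermediate
23 | 2-acetyl-3,5-bis(benzyloxy)phenyl 4-{[7-(benzyloxy)-5-methoxy-2-(4-methoxyphenyl)-4-oxo-4H-chromen-8-yl]oxy}benzoate | CC(=O)c1c(OC(=O)c2ccc(Oc3c(OCc4ccccc4)cc(OC)c4c(=O)cc(-c5ccc(OC)cc5)oc34)cc2)cc(OCc2ccccc2)cc1OCc1ccccc1 | intermediate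
24 | 1-[2,4-bis(benzyloxy)-6-hydroxyphenyl]-3-(4-{[7-(benzyloxy)-5-methoxy-2-(4-methoxyphenyl)-4-oxo-4H-chromen-8-yl]oxy}phenyl)propane-1,3-dione (not isolated) | O=C(CC(=O)c1c(O)cc(OCc2ccccc2)cc1OCc1ccccc1)c1ccc(Oc2c(OCc3ccccc3)cc(OC)c3c(=O)cc(-c4ccc(OC)cc4)oc23)cc1 | intermediate
25 | 5,7-bis(benzyloxy)-2-(4-{[7-(benzyloxy)-5-methoxy-2-(4-methoxyphenyl)-4-oxo-4H-chromen-8-yl]oxy}phenyl)-4H-chromen-4-one | COc1ccc(-c2cc(=O)c3c(OC)cc(OCc4ccccc4)c(Oc4ccc(-c5cc(=O)c6c(OCc7ccccc7)cc(OCc7ccccc7)cc6o5)cc4)c3o2)cc1 | intermediate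

**Totals**
Total step count: 14. Longest linear sequence: 13 steps (steps 1–10 and 12–14; step 11 is a one-step side branch).

**Steps most likely to fail**

Step 5. The terminal ynol ether may hydrate or oligomerise faster than it cycloadds, or the cycloaddition may proceed with mixed para/meta orientation. The fallback uses known chemistry and sets out from phenol 5. Nucleophilic aromatic substitution of its potassium salt on 4-fluorobenzaldehyde (K2CO3, DMF, 120 °C) should give 4-[2,6-bis(benzyloxy)-4-methoxyphenoxy]benzaldehyde F1. Pinnick oxidation (NaClO2, NaH2PO4, 2-methyl-2-butene, t-BuOH/H2O) should then give 4-[2,6-bis(benzyloxy)-4-methoxyphenoxy]benzoic acid F2. Methylation (MeI, K2CO3, DMF) returns to the route at benzoate 13. The price is a crowded C–O coupling, which is the bond construction the pyrone route is meant to avoid.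

Step 4. The unprotected ethynyl ether may be lost during aqueous work-up and concentration through hydration to the aryl acetate or through oligomerisation. The fallback sets out from dichlorovinyl ether 7. After the same treatment with n-BuLi, acetylide 9 would be quenched with i-Pr3SiCl instead of water to give the chromatographable, storable {[2,6-bis(benzyloxy)-4-methoxyphenoxy]ethynyl}tri(propan-2-yl)silane F3. Desilylation with Bu4NF in THF at −20 °C, directly before the cycloaddition, returns to the route at ynol ether 10 as a fresh solution.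

Step 14. The chelated methyl ether may be cleaved incompletely, benzyl cations may be transferred to the electron-rich rings, or acid-promoted opening and reclosure of the pyranone ring (Wessely–Moser isomerisation) may move the aryloxy group from C8 to C6. The fallback sets out from 25 and separates the two deprotections. Hydrogenolysis (H2, Pd(OH)2/C, THF/MeOH) should give 5,7-dihydroxy-2-(4-{[7-hydroxy-5-methoxy-2-(4-methoxyphenyl)-4-oxo-4H-chromen-8-yl]oxy}phenyl)-4H-chromen-4-one F4. Chelation-controlled peri-demethylation with AlCl3 in MeCN at 50 °C then returns to the route at target 1.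

**Further compounds**
F1 | step 5 | 4-[2,6-bis(benzyloxy)-4-methoxyphenoxy]benzaldehyde | O=Cc1ccc(Oc2c(OCc3ccccc3)cc(OC)cc2OCc2ccccc2)cc1
F2 | step 5 | 4-[2,6-bis(benzyloxy)-4-methoxyphenoxy]benzoic acid | OC(=O)c1ccc(Oc2c(OCc3ccccc3)cc(OC)cc2OCc2ccccc2)cc1
F3 | step 4 | {[2,6-bis(benzyloxy)-4-methoxyphenoxy]ethynyl}tri(propan-2-yl)silane | COc1cc(OCc2ccccc2)c(OC#C[Si](C(C)C)(C(C)C)C(C)C)c(OCc2ccccc2)c1
F4 | step 14 | 5,7-dihydroxy-2-(4-{[7-hydroxy-5-methoxy-2-(4-methoxyphenyl)-4-oxo-4H-chromen-8-yl]oxy}phenyl)-4H-chromen-4-one | COc1ccc(-c2cc(=O)c3c(OC)cc(O)c(Oc4ccc(-c5cc(=O)c6c(O)cc(O)cc6o5)cc4)c3o2)cc1
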